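## The problem

The target joins two carbocycles through a five-carbon chain. Ring A is C1–C6 (C1 carries the chain, C2 is the oxirane CH, C3 and C6 are carbinols, C4 carries the hydroxymethyl carbon C7, C4=C5). The chain is C1′–C5′ (C1′ carbinol, 2′Z trisubstituted and 4′E disubstituted alkenes, methyl on C3′). Ring B is C1″–C6″ (C2″ gem-dimethyl, C3″ carbinol, C6″ tertiary carbinol).

Ring A and C1′ hold five contiguous stereocentres around a fully substituted oxirane carbon (C1 R, C2 S, C3 R, C6 S, C1′ S). The two ring hydroxyls are cis to each other and trans to the oxirane, and the C1′ hydroxyl is erythro to the C1–O bond. Inside this array control can be relayed: cis oxygens at C3 and C6 leave one face of a C1=C2 alkene open, and a C1′ hydroxyl can deliver oxygen to it. Ring B (C1″ R, C3″ R, C6″ R) is too remote to be influenced, so both halves must be made as single enantiomers and then joined.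

The chain needs the less stable 2′Z geometry next to a secondary carbinol, which excludes equilibrating olefinations. The fragile groups are the epoxy alcohols (Payne migration with base, opening with acid), the doubly allylic C1′ carbinol, the tertiary C6″ alcohol, and any cyclohexa-1,4-diene precursor of ring A with leaving groups at C3 and C6 (aromatisation).

The enabling feature is that ring A without its oxirane is a cyclohexa-1,4-diene. Its cis 1,4-oxygens at C3/C6 and its para carbon substituents at C1/C4 are the imprint of a [4+2] union of a 1,4-dioxygenated 2-substituted butadiene (C3–C4–C5–C6 with C7) and an acyl alkyne (C2, C1, C1′).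

## Retrosynthesis

**Silicon removal and the C3′–C4′ bond.** Target 28 is the fluoride-deprotection product of 27, in which all hydroxyls except C1′–OH carry silicon. The last skeletal cut is C3′–C4′, between the two alkenes. It gives the (Z)-alkenyl iodide 18 (ring A with all five stereocentres) and the (E)-alkenylboronate 26 (ring B). The neighbouring cut C1′–C2′ would create C1′ by an uncontrolled addition of a dienyl metal to an aldehyde. Cutting C4′=C5′ would require a basic olefination of a hindered β-oxygenated aldehyde. The forward coupling only has to preserve two preset alkene geometries and tolerate a free carbinol and an epoxide.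

**The oxirane.** 18 is derived from the divinyl-type carbinol 17 by hydroxyl-directed epoxidation of C1=C2. The target is erythro at C1′/C1 with the oxirane anti to both ring oxygens, which is what a tartrate–titanium epoxidation of the (1′S) carbinol delivers. Reagent, carbinol and ring bias all point to the same face. Nucleophilic epoxidation of an enone precursor would expose the cyclohexa-1,4-diene to base. Epoxidising before C1′ exists would leave C1′ to be set next to a quaternary oxirane carbon, where chelated and open models predict opposite outcomes.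

**The iodoalkene.** 17 comes from the propargylic alcohol 15 by trans-hydroalumination and iodinolysis. This cuts nothing in the skeleton and fixes the 2′Z geometry by mechanism. It is done before the epoxidation because hydride reagents open epoxy alcohols.

**C1′ and the C1′–C2′ bond.** 15 is the reduction product of ynone 14, which comes from Weinreb amide 13 by acetylide addition, and 13 from imide 12 by amide exchange. An alkynyl ketone is the best substrate class for reagent-controlled reduction (linear small group against a branched ring), so C1′ is set independently of the ring. The acyl carbon of the cycloaddition thus becomes C1′ without redox detours.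

**Ring A (key disconnection).** 12 is cut at C1–C6 and C2–C3 into diene 8 and the propioloyl imide 11. One step then forms the ring, the cis C3/C6 oxygens and their absolute configuration, and leaves C1=C2 for the oxirane. The precursors are achiral and the product carries every ring A carbon at its final oxidation level. The forward reaction must select one enantiomer, keep the cis relationship and give the para regiochemistry.

**Diene and dienophile.** An open-chain tris(silyloxy) diene would need its fully substituted enol ether with the oxygen cis to the CH2O group. That is the 3Z isomer by the sequence rules, and γ-silylation of an acyclic enal does not guarantee it. Tying this oxygen to the C7 oxygen in a di-tert-butylsilylene ring makes the geometry structural and keeps all protection fluoride-labile. Diene 8 is therefore traced to enal 7, nitrile 5, ketone 4 and alkene 2, from diol 1. Imide 11 comes from acid 9 and oxazolidinone 10.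

**Ring B.** Boronate 26 is traced to aldehyde 25 (C4′ added by olefination), its silyl ether 24 and triol 23. The tertiary C6″–O bond of 23 comes from spiro epoxide 22. The exocyclic alkene of 21 and the ring itself (C1″–C2″ bond) come from radical cyclisation of the (R)-epoxide 20 of geranyl acetate 19. The epoxide carbon becomes C3″ and relays its configuration to C1″ (chair cyclisation) and C6″ (equatorial epoxidation).

## Roads not taken

**Alternative 1:** The cut is the two C–O bonds of the oxirane, made while C4=C5 is masked in a norbornene template. The endo adduct A2 of a quinone diester is epoxidised on its convex face by alkaline hydroperoxide (Weitz–Scheffer) to give A1. The template is later expelled by retro-Diels–Alder reaction.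
- Merits: the bicyclic frame decides the oxirane face. Hydride delivery from the same convex face could also set both ring carbinols trans to the oxirane. Both carbon substituents of ring A are present as esters.
- Weak points: A2 is racemic unless an asymmetric step or a resolution is added, so the key step does not address absolute configuration. Two ketones and two esters must be told apart, one ester ending as C7–OH and the other as the C1′ carbonyl on an oxirane carbon. The thermal unmasking must be run on an epoxy diol. Nothing helps with C1′.
- Comparison: in control of the oxirane face this road is at least as safe as the chosen one, whose epoxidation depends on a hindered alkene. The chosen plan sets against this one catalytic step that gives the ring, both carbinols at their final oxidation level and the absolute configuration, with C1′ arriving as an acyl carbon.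

**Alternative 2:** The cut is C1″–C2″ of ring B together with C6″–O. The (6R)-epoxygeranyl tert-butyl carbonate A4 is opened by a Lewis acid (BF3·OEt2) at low temperature. The 2,3-alkene attacks the tertiary epoxide carbon and the carbonate oxygen captures the cation, giving the trans-fused cyclic carbonate A3.
- Merits: one step sets all three ring B stereocentres, including the equatorial tertiary C–O bond. Hydrolysis of A3 would give triol 23 of the present route, about one step sooner than steps 14–16.
- Weak points: Lewis-acid opening of a monoepoxide with a single alkene competes with hydride shift to a ketone, proton loss and capture by the C3″ oxygen. Carbonate capture in a carbocyclisation has thin precedent. The step leaves the ring A stereopentad, the 2′Z alkene and the union untouched.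
- Comparison: for ring B alone this is the shorter idea and could replace steps 14–16. It was not made the centre of the plan because it solves the half of the molecule for which dependable routes exist, whereas the chosen key step addresses ring A.

**Alternative 3:** The cuts are C1′–C2′ and C3′–C4′ at once. Ni(cod)2 (zerovalent nickel) joins the ring A epoxy aldehyde A6, propyne A8 and the (E)-alkenylzinc chloride A7. Oxidative cyclisation gives an oxanickelacycle, and alkenyl transfer and reductive elimination follow, giving A5.
- Merits: it is the most convergent assembly. Syn addition across the alkyne gives 2′Z by mechanism, and one step replaces steps 8–11 and 20 of the chosen route.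
- Weak points: regiochemistry rests on the small difference between H and CH3 of A8. C1′ is left to an addition to a quaternary α-epoxy aldehyde. A6 offers low-valent nickel an epoxide beside a carbonyl. A7 can add directly or homocouple. The alternative also presupposes A6, that is, a solution for ring A.
- Comparison: in step economy this road is clearly better. The chosen plan spends five steps on the same two bonds but fixes regiochemistry (acetylide addition), geometry (trans-hydroalumination) and C1′ configuration (reagent-controlled reduction) in separate, mechanistically defined steps.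

Key step: step 7

Assumption: the induction in step 7 is rationalised by transferring the distorted square-planar chelate model of copper bis(oxazoline) imide complexes to the alkynoyl imide, with the diene body under the acyl oxygen. The ligand enantiomer that leads to 12 is to be established by correlation.

## Route

Step 1
Reactants: 1 2-methylidenepropane-1,3-diol
Product: 2 2,2-di-tert-butyl-5-methylidene-1,3,2-dioxasilinane
Conditions: tBu2Si(OTf)2, 2,6-lutidine, CH2Cl2, 0 °C
Reagents that add atoms: di-tert-butylsilyl bis(trifluoromethanesulfonate), CC(C)(C)[Si](OS(=O)(=O)C(F)(F)F)(OS(=O)(=O)C(F)(F)F)C(C)(C)C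
Why: Silylene formation of a 1,3-diol with the bis(triflate) is fast; the six-membered di-tert-butylsilylene survives ozone, hydride, base and mild Lewis acids and is cleaved by fluoride at the end.

Step 2
Reactants: 2 2,2-di-tert-butyl-5-methylidene-1,3,2-dioxasilinane
Product: 4 2,2-di-tert-butyl-1,3,2-dioxasilinan-5-one, via spiro ozonide 3 (not isolated)
Conditions: O3, CH2Cl2, −78 °C; then Me2S, −78 °C to rt
Reagents that add atoms: ozone, [O-][O+]=O
Why: Ozonolysis of a 1,1-disubstituted alkene with reductive work-up; silyl ethers are inert to ozone and the symmetrical ketone needs no regiocontrol.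

Step 3
Reactants: 4 2,2-di-tert-butyl-1,3,2-dioxasilinan-5-one
Product: 5 2-(2,2-di-tert-butyl-1,3,2-dioxasilinan-5-ylidene)acetonitrile
Conditions: (EtO)2P(O)CH2CN, NaH, THF, 0 °C to rt
Reagents that add atoms: diethyl (cyanomethyl)phosphonate, N#CCP(=O)(OCC)OCC
Why: Horner–Wadsworth–Emmons olefination of a ketone with the cyanomethylphosphonate anion, as used on protected dihydroxyacetones; the ketone is symmetrical, so the new alkene has no geometry to control.

Step 4
Reactants: 5 2-(2,2-di-tert-butyl-1,3,2-dioxasilinan-5-ylidene)acetonitrile
Product: 7 2-(2,2-di-tert-butyl-1,3,2-dioxasilinan-5-ylidene)acetaldehyde, via N-alumino imine 6 (not isolated)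
Conditions: iBu2AlH (1.1 equiv), toluene, −78 °C; then aq. sodium potassium tartrate
Reagents that add atoms: water, O
Why: Partial reduction of a nitrile by iBu2AlH stops at the N-alumino imine, which hydrolyses to the enal on work-up; the conjugated alkene and the silylene are untouched at −78 °C.

Step 5
Reactants: 7 2-(2,2-di-tert-butyl-1,3,2-dioxasilinan-5-ylidene)acetaldehyde
Product: 8 diene 2,2-di-tert-butyl-5-[(E)-2-(tert-butyldimethylsilyloxy)ethenyl]-4H-1,3,2-dioxasiline
Conditions: TBSOTf, Et3N, Et2O, 0 °C; filtration through basic alumina
Reagents that add atoms: tert-butyldimethylsilyl trifluoromethanesulfonate, CC(C)(C)[Si](C)(C)OS(=O)(=O)C(F)(F)F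
Why: Silyl dienol ether formation from an enal (O-silylation, then γ-deprotonation by the amine); the only γ-hydrogens are those of the ring CH2O groups, so the new ring enol ether is held by the silylene with its oxygen cis to the CH2O carbon. The exocyclic enol ether should form E from the s-trans oxocarbenium ion, as with other enals.

Step 6
Reactants: 9 propiolic acid; 10 1,3-oxazolidin-2-one
Product: 11 3-(prop-2-ynoyl)-1,3-oxazolidin-2-one
Conditions: DCC, DMAP (5 mol %), CH2Cl2, −10 to 0 °C
Reagents that add atoms: none
Why: Carbodiimide-mediated N-acylation of an oxazolidinone through the O-acylisourea; low temperature and little DMAP limit conjugate addition to the ynoate.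

Step 7
Reactants: 8 diene 2,2-di-tert-butyl-5-[(E)-2-(tert-butyldimethylsilyloxy)ethenyl]-4H-1,3,2-dioxasiline; 11 3-(prop-2-ynoyl)-1,3-oxazolidin-2-one
Product: 12 ring A imide 3-{[(6S,8aS)-2,2-di-tert-butyl-6-(tert-butyldimethylsilyloxy)-6,8a-dihydro-4H-1,3,2-benzodioxasilin-7-yl]carbonyl}-1,3-oxazolidin-2-one
Conditions: Cu(OTf)2 (10 mol %), tBu-box (11 mol %, enantiomer giving the (6S,8aS) adduct), 4 Å MS, CH2Cl2, −78 to −40 °C
Reagents that add atoms: none
Why: Proposed new method: imide 11 chelates the divalent copper centre of Cu(OTf)2/tBu-box through both carbonyl oxygens, which lowers the LUMO of the alkyne π bond conjugated to the acyl group, and the s-cis diene 8 adds in a concerted, asynchronous [4+2] cycloaddition; the closest known reactions are copper bis(oxazoline)-catalysed Diels–Alder reactions of acryloyl and propioloyl amide-type dienophiles with cyclic dienes and thermal additions of 1,4-dioxygenated dienes to acetylenic esters. Ring A closes in this one event by suprafacial bonding of both diene termini to one face of the alkyne (C1–C6 and C2–C3), giving the cyclohexa-1,4-diene with C1=C2 left for the later oxirane. C3 and C6 emerge cis because both oxygens are outward-pointing substituents of the diene, the C6 oxygen through the E enol ether of step 5 and the C3 oxygen through the silylene ring. Their absolute configuration is the product of two choices, the alkyne face left open by the tert-butyl group of the ligand and the placement of the diene body under the acyl oxygen with its OTBS terminus turned away from the ligand, and with the ligand of the appropriate handedness this combination is expected to give the (6S,8aS) adduct. The regiochemistry needed is para: the ring terminus of 8, activated by the OTBS donor at the far end and by the substituent on its neighbour, should bond first to the β-carbon of the ynoyl imide, so that the acyl carbon meets the less hindered CH(OTBS) terminus. Low temperature, molecular sieves and a base-free medium are meant to hold back a stepwise Mukaiyama–Michael path and the loss of silanol that would aromatise the product.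

Step 8
Reactants: 12 ring A imide
Product: 13 Weinreb amide (6S,8aS)-2,2-di-tert-butyl-6-(tert-butyldimethylsilyloxy)-N-methoxy-N-methyl-6,8a-dihydro-4H-1,3,2-benzodioxasiline-7-carboxamide
Conditions: MeNH(OMe)·HCl, AlMe3, CH2Cl2, −20 to 0 °C; aq. sodium potassium tartrate
Reagents that add atoms: N,O-dimethylhydroxylamine hydrochloride, CNOC.Cl
Why: Aluminium amide exchange of an N-acyl oxazolidinone to the Weinreb amide, a standard transamination that avoids hydroxide and alkoxide, which could trigger 1,4-elimination across the ring; both stereocentres are untouched.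

Step 9
Reactants: 13 Weinreb amide
Product: 14 ynone 1-[(6S,8aS)-2,2-di-tert-butyl-6-(tert-butyldimethylsilyloxy)-6,8a-dihydro-4H-1,3,2-benzodioxasilin-7-yl]but-2-yn-1-one
Conditions: MeC≡CMgBr, THF, −20 to 0 °C; cold pH 7 phosphate buffer
Reagents that add atoms: prop-1-ynylmagnesium bromide, CC#C[Mg]Br
Why: Acetylide addition to a Weinreb amide stops at the chelated tetrahedral adduct and releases the ynone on buffered work-up; the alkyne is attached through its terminal carbon, which places C2′ and C3′ without any regiochemical question.

Step 10
Reactants: 14 ynone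
Product: 15 propargylic alcohol (1S)-1-[(6S,8aS)-2,2-di-tert-butyl-6-(tert-butyldimethylsilyloxy)-6,8a-dihydro-4H-1,3,2-benzodioxasilin-7-yl]but-2-yn-1-ol
Conditions: (R)-Me-CBS oxazaborolidine, catecholborane, toluene, −78 °C
Reagents that add atoms: none
Why: Corey–Bakshi–Shibata reduction of an alkynyl ketone, with the linear propynyl group as the small substituent and the branched cyclohexadienyl group as the large one; the (R)-catalyst should give the (1′S) carbinol. Any ring enantiomer left from step 7 becomes a separable diastereomer here.

Step 11
Reactants: 15 propargylic alcohol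
Product: 17 iodoalkenyl carbinol (1S,2Z)-1-[(6S,8aS)-2,2-di-tert-butyl-6-(tert-butyldimethylsilyloxy)-6,8a-dihydro-4H-1,3,2-benzodioxasilin-7-yl]-3-iodobut-2-en-1-ol, via cyclic alkenylalanate 16 (not isolated)
Conditions: NaAlH2(OCH2CH2OMe)2, THF, 0 °C to rt; then I2, THF, −78 °C
Reagents that add atoms: iodine, II
Why: Hydroxyl-directed trans-hydroalumination of a propargylic alcohol (hydride to C2′, aluminium on C3′) followed by iodinolysis with retention gives the (Z)-3-iodoallylic alcohol; the 2′Z geometry is fixed by mechanism.

Step 12
Reactants: 17 iodoalkenyl carbinol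
Product: 18 epoxy iodide (1S,2Z)-3-iodo-1-[C1–C2 oxirane of the ring of 17 on the face opposite both silyloxy groups; C1 S C2 S C3 R C6 S]but-2-en-1-ol
Conditions: Ti(OiPr)4, L-(+)-diisopropyl tartrate, tBuOOH, 4 Å MS, CH2Cl2, −20 °C
Reagents that add atoms: tert-butyl hydroperoxide, CC(C)(C)OO
Why: Sharpless epoxidation of a secondary allylic alcohol with a 2-substituent and an E 3-substituent; with L-(+)-tartrate the (1′S) carbinol is the fast-reacting, erythro-selective partner, and oxygen goes to the ring face opposite both silyloxy groups, so reagent, carbinol and ring bias agree. The iodoalkene is electron-poor, cis-substituted and mismatched, and should stay intact.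

Step 13
Reactants: 19 geranyl acetate
Product: 20 (2E)-5-[(2R)-3,3-dimethyloxiran-2-yl]-3-methylpent-2-en-1-yl acetate
Conditions: D-fructose-derived Shi ketone (0.3 equiv), KHSO5 (Oxone), K2CO3, Bu4NHSO4, MeCN–(MeO)2CH2–aq. Na2B4O7 buffer, 0 °C
Reagents that add atoms: potassium peroxymonosulfate, [K+].[O-]S(=O)(=O)OO
Why: Shi epoxidation; the chiral dioxirane attacks the electron-rich 6,7-alkene in preference to the 2,3-alkene deactivated by the allylic acetate, and should give the (R)-epoxide of the trisubstituted alkene through the spiro transition state.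

Step 14
Reactants: 20 (R)-6,7-epoxygeranyl acetate
Product: 21 [(1S,3R)-3-hydroxy-2,2-dimethyl-6-methylidenecyclohexyl]methyl acetate
Conditions: Cp2TiCl2 (2.2 equiv), Mn powder, THF, rt; aq. HCl work-up
Reagents that add atoms: none
Why: Titanocene-mediated radical epoxide–alkene cyclisation: trivalent titanium opens the epoxide to the tertiary radical, which closes 6-endo through a chair onto the 2,3-alkene (hydroxyl and acetoxymethyl both equatorial, hence cis). The cyclic radical is trapped by a second titanium centre and loses hydride to give the exocyclic alkene.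

Step 15
Reactants: 21 exo-methylene hydroxy acetate
Product: 22 [(3R,4S,6R)-6-hydroxy-5,5-dimethyl-1-oxaspiro[2.5]octan-4-yl]methyl acetate
Conditions: mCPBA, NaHCO3, CH2Cl2, 0 °C
Reagents that add atoms: 3-chloroperoxybenzoic acid, O=C(OO)c1cccc(Cl)c1
Why: Peracid epoxidation of the exocyclic alkene from the equatorial direction, away from the axial methyl of C2″ that stands 1,3 to the alkene carbon, as in 8(17)-labdene and drimene series; the oxirane oxygen ends equatorial at C6″.

Step 16
Reactants: 22 spiro epoxide
Product: 23 (1R,2S,4R)-2-(hydroxymethyl)-1,3,3-trimethylcyclohexane-1,4-diol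
Conditions: LiAlH4, THF, 0 °C to rt
Reagents that add atoms: none
Why: Hydride opens the spiro epoxide at its CH2 terminus, leaving the tertiary C6″–O bond untouched (equatorial hydroxyl, axial methyl), and reduces the acetate in the same operation.

Step 17
Reactants: 23 ring B triol
Product: 24 tris(triethylsilyl) ether of 23
Conditions: Et3SiOTf, 2,6-lutidine, CH2Cl2, −78 to 0 °C
Reagents that add atoms: triethylsilyl trifluoromethanesulfonate, CC[Si](CC)(CC)OS(=O)(=O)C(F)(F)F
Why: Exhaustive silylation with the silyl triflate, which is reactive enough for the tertiary hydroxyl.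

Step 18
Reactants: 24 tris(triethylsilyl) ether
Product: 25 (1R,3R,6R)-2,2,6-trimethyl-3,6-bis(triethylsilyloxy)cyclohexane-1-carbaldehyde
Conditions: (COCl)2, DMSO, CH2Cl2, −78 to −40 °C; then Et3N, −78 °C to rt
Reagents that add atoms: none
Why: Under Swern conditions a primary triethylsilyl ether is cleaved by the chlorosulfonium salt and oxidised to the aldehyde, while secondary and tertiary silyl ethers remain; the aldehyde is never exposed as a free β-hydroxy aldehyde.

Step 19
Reactants: 25 ring B aldehyde
Product: 26 alkenylboronate 2-[(E)-2-{(1R,3R,6R)-2,2,6-trimethyl-3,6-bis(triethylsilyloxy)cyclohexyl}ethenyl]-4,4,5,5-tetramethyl-1,3,2-dioxaborolane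
Conditions: Cl2CHB(pin), CrCl2, LiI, THF, rt
Reagents that add atoms: 2-(dichloromethyl)-4,4,5,5-tetramethyl-1,3,2-dioxaborolane, ClC(Cl)B1OC(C)(C)C(C)(C)O1
Why: Takai–Utimoto olefination with the boryl-substituted geminal dichromium reagent converts aldehydes into (E)-alkenylboronates and supplies C4′; the reagent is non-basic, so the β-silyloxy aldehyde should neither epimerise nor eliminate.

Step 20
Reactants: 18 epoxy iodide; 26 alkenylboronate
Product: 27 silyl-protected target (C3–O/C7–O di-tert-butylsilylene; C6–OTBS; C3″–OTES; C6″–OTES; C1′–OH free)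
Conditions: Pd(PPh3)4 (10 mol %), TlOEt, THF–H2O 3:1, rt
Reagents that add atoms: none
Why: Suzuki–Miyaura coupling of an alkenyl iodide with an alkenylboronate proceeds with retention at both partners and gives the (2′Z,4′E)-diene; thallium ethoxide allows room temperature and short contact, which spares the epoxy alcohol.

Step 21
Reactants: 27 silyl-protected target
Product: 28 target
Conditions: HF·pyridine, pyridine, THF, 0 °C to rt
Reagents that add atoms: none
Why: Buffered fluoride cleaves the silylene, the allylic tert-butyldimethylsilyl ether and both triethylsilyl ethers without strong acid or base, as the epoxy alcohols and the doubly allylic C1′ carbinol require.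

## Compound list

1 | 2-methylidenepropane-1,3-diol | C=C(CO)CO | starting material
2 | 2,2-di-tert-butyl-5-methylidene-1,3,2-dioxasilinane | C=C1CO[Si](C(C)(C)C)(C(C)(C)C)OC1 | intermediate
3 | spiro ozonide of 2, 8,8-di-tert-butyl-1,2,4,7,9-pentaoxa-8-silaspiro[4.5]decane (not isolated) | C1OOC2(O1)CO[Si](C(C)(C)C)(C(C)(C)C)OC2 | intermediate
4 | 2,2-di-tert-butyl-1,3,2-dioxasilinan-5-one | O=C1CO[Si](C(C)(C)C)(C(C)(C)C)OC1 | intermediate
5 | 2-(2,2-di-tert-butyl-1,3,2-dioxasilinan-5-ylidene)acetonitrile | N#CC=C1CO[Si](C(C)(C)C)(C(C)(C)C)OC1 | intermediate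
6 | N-alumino imine, N-(diisobutylalumanyl)-2-(2,2-di-tert-butyl-1,3,2-dioxasilinan-5-ylidene)ethan-1-imine (not isolated) | CC(C)C[Al](CC(C)C)N=CC=C1CO[Si](C(C)(C)C)(C(C)(C)C)OC1 | intermediate
7 | 2-(2,2-di-tert-butyl-1,3,2-dioxasilinan-5-ylidene)acetaldehyde | O=CC=C1CO[Si](C(C)(C)C)(C(C)(C)C)OC1 | intermediate
8 | diene, 2,2-di-tert-butyl-5-[(E)-2-(tert-butyldimethylsilyloxy)ethenyl]-4H-1,3,2-dioxasiline | CC(C)(C)[Si](C)(C)O/C=C/C1=CO[Si](C(C)(C)C)(C(C)(C)C)OC1 | intermediate
9 | propiolic acid (prop-2-ynoic acid) | C#CC(=O)O | starting material
10 | 1,3-oxazolidin-2-one | O=C1NCCO1 | starting material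
11 | 3-(prop-2-ynoyl)-1,3-oxazolidin-2-one | C#CC(=O)N1CCOC1=O | intermediate
12 | ring A imide, 3-{[(6S,8aS)-2,2-di-tert-butyl-6-(tert-butyldimethylsilyloxy)-6,8a-dihydro-4H-1,3,2-benzodioxasilin-7-yl]carbonyl}-1,3-oxazolidin-2-one | O=C(N1CCOC1=O)C2=C[C@@H]3O[Si](C(C)(C)C)(C(C)(C)C)OCC3=C[C@@H]2O[Si](C)(C)C(C)(C)C | intermediate
13 | Weinreb amide, (6S,8aS)-2,2-di-tert-butyl-6-(tert-butyldimethylsilyloxy)-N-methoxy-N-methyl-6,8a-dihydro-4H-1,3,2-benzodioxasiline-7-carboxamide | CON(C)C(=O)C1=C[C@@H]2O[Si](C(C)(C)C)(C(C)(C)C)OCC2=C[C@@H]1O[Si](C)(C)C(C)(C)C | intermediate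
14 | ynone, 1-[(6S,8aS)-2,2-di-tert-butyl-6-(tert-butyldimethylsilyloxy)-6,8a-dihydro-4H-1,3,2-benzodioxasilin-7-yl]but-2-yn-1-one | CC#CC(=O)C1=C[C@@H]2O[Si](C(C)(C)C)(C(C)(C)C)OCC2=C[C@@H]1O[Si](C)(C)C(C)(C)C | intermediate
15 | propargylic alcohol, (1S)-1-[(6S,8aS)-2,2-di-tert-butyl-6-(tert-butyldimethylsilyloxy)-6,8a-dihydro-4H-1,3,2-benzodioxasilin-7-yl]but-2-yn-1-ol | CC#C[C@H](O)C1=C[C@@H]2O[Si](C(C)(C)C)(C(C)(C)C)OCC2=C[C@@H]1O[Si](C)(C)C(C)(C)C | intermediate
16 | cyclic sodium alkenylalanate from 15, five-membered O–Al–C3′=C2′–C1′ ring with two 2-methoxyethoxy groups on aluminium (not isolated) | C/C1=C/[C@@H](C2=C[C@@H]3O[Si](C(C)(C)C)(C(C)(C)C)OCC3=C[C@@H]2O[Si](C)(C)C(C)(C)C)O[Al-]1(OCCOC)OCCOC.[Na+] | intermediate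
17 | iodoalkenyl carbinol, (1S,2Z)-1-[(6S,8aS)-2,2-di-tert-butyl-6-(tert-butyldimethylsilyloxy)-6,8a-dihydro-4H-1,3,2-benzodioxasilin-7-yl]-3-iodobut-2-en-1-ol | C/C(I)=C/[C@H](O)C1=C[C@@H]2O[Si](C(C)(C)C)(C(C)(C)C)OCC2=C[C@@H]1O[Si](C)(C)C(C)(C)C | intermediate
18 | epoxy iodide, C1–C2 oxirane of 17 anti to both silyloxy groups (C1 S, C2 S, C3 R, C6 S, C1′ S, 2′Z) | C/C(I)=C/[C@H](O)[C@]12O[C@H]1[C@@H]3O[Si](C(C)(C)C)(C(C)(C)C)OCC3=C[C@@H]2O[Si](C)(C)C(C)(C)C | intermediate
19 | geranyl acetate, (2E)-3,7-dimethylocta-2,6-dien-1-yl acetate | CC(=O)OC/C=C(\C)CCC=C(C)C | starting material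
20 | (R)-6,7-epoxygeranyl acetate, (2E)-5-[(2R)-3,3-dimethyloxiran-2-yl]-3-methylpent-2-en-1-yl acetate | CC(=O)OC/C=C(\C)CC[C@H]1OC1(C)C | intermediate
21 | [(1S,3R)-3-hydroxy-2,2-dimethyl-6-methylidenecyclohexyl]methyl acetate | CC(=O)OC[C@@H]1C(C)(C)[C@H](O)CCC1=C | intermediate
22 | [(3R,4S,6R)-6-hydroxy-5,5-dimethyl-1-oxaspiro[2.5]octan-4-yl]methyl acetate | CC(=O)OC[C@@H]1C(C)(C)[C@H](O)CC[C@]12CO2 | intermediate
23 | (1R,2S,4R)-2-(hydroxymethyl)-1,3,3-trimethylcyclohexane-1,4-diol | OC[C@@H]1C(C)(C)[C@H](O)CC[C@@]1(C)O | intermediate
24 | tris(triethylsilyl) ether of 23 | CC[Si](CC)(CC)OC[C@@H]1C(C)(C)[C@H](O[Si](CC)(CC)CC)CC[C@@]1(C)O[Si](CC)(CC)CC | intermediate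
25 | (1R,3R,6R)-2,2,6-trimethyl-3,6-bis(triethylsilyloxy)cyclohexane-1-carbaldehyde | O=C[C@@H]1C(C)(C)[C@H](O[Si](CC)(CC)CC)CC[C@@]1(C)O[Si](CC)(CC)CC | intermediate
26 | 2-[(E)-2-{(1R,3R,6R)-2,2,6-trimethyl-3,6-bis(triethylsilyloxy)cyclohexyl}ethenyl]-4,4,5,5-tetramethyl-1,3,2-dioxaborolane | CC1(C)OB(/C=C/[C@@H]2C(C)(C)[C@H](O[Si](CC)(CC)CC)CC[C@@]2(C)O[Si](CC)(CC)CC)OC1(C)C | intermediate
27 | silyl-protected target (C3–O/C7–O di-tert-butylsilylene, C6–OTBS, C3″–OTES, C6″–OTES, C1′–OH free) | CC(=C/[C@H](O)[C@]12O[C@H]1[C@@H]3O[Si](C(C)(C)C)(C(C)(C)C)OCC3=C[C@@H]2O[Si](C)(C)C(C)(C)C)/C=C/[C@@H]4C(C)(C)[C@H](O[Si](CC)(CC)CC)CC[C@@]4(C)O[Si](CC)(CC)CC | intermediate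
28 | target (C1 R, C2 S, C3 R, C6 S, C1′ S, 2′Z, 4′E, C1″ R, C3″ R, C6″ R) | CC(=C/[C@H](O)[C@]12O[C@H]1[C@H](O)C(CO)=C[C@@H]2O)/C=C/[C@@H]1C(C)(C)[C@H](O)CC[C@@]1(C)O | target

## Step count and risks

Total: 21 steps. Longest linear sequence: 13 steps from 1 (steps 1–5, 7–12, 20, 21). The ring B branch has 7 steps (13–19) before the union.

**Step 7 (key step, proposed new method).** Three things may go wrong.
- Enantioselectivity may erode, because face selection at the alkyne and the orientation of the diene are independent choices whose product fixes the configuration.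
- The reaction may divert into a stepwise Mukaiyama–Michael addition with slow or no ring closure, which would cost the cis relationship or give open-chain material, and bonding may occur in the other regiochemical sense.
- The doubly allylic product may lose silanol under Lewis acid and aromatise.

Fallback with known chemistry, setting out from 8 and 11: the two are heated without catalyst in toluene, as in additions of 1,4-dioxygenated dienes to acetylenic carbonyl compounds. This gives 12 as a racemate, that is, together with the enantiomeric imide F1. The racemate is carried through steps 8 and 9, giving 13 with the enantiomeric Weinreb amide F2 and 14 with the enantiomeric ynone F3. The reagent-controlled reduction of step 10 then turns the two ring enantiomers into 15 and the diastereomeric propargylic alcohol F4, which are separated by chromatography. The route is rejoined at 15, at the cost of half the ring A material.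

**Step 8.** The 3,6-disilyloxycyclohexa-1,4-diene may undergo 1,4-elimination to an arene under the Lewis-acidic aluminium amide. The amide may also attack the ring carbonyl of the oxazolidinone, because the acyl group is hindered. Fallback from 12: reductive cleavage with LiBH4 (THF–MeOH, 0 °C) gives the primary allylic alcohol F5, and MnO2 gives the enal F6. MeC≡CMgBr at −78 °C gives 15 together with its C1′ epimer F7, and MnO2 oxidation of this mixture returns the route at 14.

**Step 12.** Oxygen transfer may be slow, because the alkene is trisubstituted, flanked by two allylic oxygens and attached to a carbinol carrying a bulky cis-iodoalkenyl group that crowds the titanium tartrate. Slow transfer would leave starting material or allow oxidation elsewhere. Fallback from 15: the same tartrate-controlled epoxidation is run one step earlier on 15, whose carbinol carries only the small linear propynyl group, giving the epoxy propargylic alcohol F8. Hydride reagents are then excluded, so the alkyne is converted by ruthenium-catalysed trans-hydrosilylation ([Cp*Ru(MeCN)3]PF6, BnMe2SiH, silicon to the distal carbon) into the (Z)-alkenylsilane F9. Iododesilylation with N-iodosuccinimide with retention returns the route at 18.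

**Step 18.** The hindered, neopentyl-like primary silyl ether may react incompletely, or the secondary silyl ether may be lost. Fallback from 23: the primary hydroxyl of the free triol is oxidised selectively (TEMPO, PhI(OAc)2) to the dihydroxy aldehyde F10. Both remaining hydroxyls are then silylated (Et3SiOTf, 2,6-lutidine, −78 °C), returning at 25.

**Step 21.** The time needed to cleave the tertiary silyl ether and the silylene may allow ionisation of the doubly allylic C1′ carbinol or opening or migration of the oxirane. Fallback from 18 and 26: silicon is removed before the union. HF·pyridine on 18 gives the iodo tetraol F11, which has no diene yet. Mild acid methanolysis (pyridinium p-toluenesulfonate, MeOH) of 26 gives the diol boronate F12. The Suzuki–Miyaura coupling of F11 and F12 under the conditions of step 20 then becomes the last step and returns at 28.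

## Further compounds

F1 | step 7 | enantiomeric imide, 3-{[(6R,8aR)-2,2-di-tert-butyl-6-(tert-butyldimethylsilyloxy)-6,8a-dihydro-4H-1,3,2-benzodioxasilin-7-yl]carbonyl}-1,3-oxazolidin-2-one | O=C(N1CCOC1=O)C2=C[C@H]3O[Si](C(C)(C)C)(C(C)(C)C)OCC3=C[C@H]2O[Si](C)(C)C(C)(C)C
F2 | step 7 | enantiomeric Weinreb amide, (6R,8aR) isomer of 13 | CON(C)C(=O)C1=C[C@H]2O[Si](C(C)(C)C)(C(C)(C)C)OCC2=C[C@H]1O[Si](C)(C)C(C)(C)C
F3 | step 7 | enantiomeric ynone, (6R,8aR) isomer of 14 | CC#CC(=O)C1=C[C@H]2O[Si](C(C)(C)C)(C(C)(C)C)OCC2=C[C@H]1O[Si](C)(C)C(C)(C)C
F4 | step 7 | diastereomeric propargylic alcohol, (1S) carbinol on the (6R,8aR) ring | CC#C[C@H](O)C1=C[C@H]2O[Si](C(C)(C)C)(C(C)(C)C)OCC2=C[C@H]1O[Si](C)(C)C(C)(C)C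
F5 | step 8 | primary allylic alcohol, [(6S,8aS)-2,2-di-tert-butyl-6-(tert-butyldimethylsilyloxy)-6,8a-dihydro-4H-1,3,2-benzodioxasilin-7-yl]methanol | OCC1=C[C@@H]2O[Si](C(C)(C)C)(C(C)(C)C)OCC2=C[C@@H]1O[Si](C)(C)C(C)(C)C
F6 | step 8 | enal, (6S,8aS)-2,2-di-tert-butyl-6-(tert-butyldimethylsilyloxy)-6,8a-dihydro-4H-1,3,2-benzodioxasiline-7-carbaldehyde | O=CC1=C[C@@H]2O[Si](C(C)(C)C)(C(C)(C)C)OCC2=C[C@@H]1O[Si](C)(C)C(C)(C)C
F7 | step 8 | C1′ epimer of 15, (1R) carbinol on the (6S,8aS) ring | CC#C[C@@H](O)C1=C[C@@H]2O[Si](C(C)(C)C)(C(C)(C)C)OCC2=C[C@@H]1O[Si](C)(C)C(C)(C)C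
F8 | step 12 | epoxy propargylic alcohol, C1–C2 oxirane of 15 anti to both silyloxy groups | CC#C[C@H](O)[C@]12O[C@H]1[C@@H]3O[Si](C(C)(C)C)(C(C)(C)C)OCC3=C[C@@H]2O[Si](C)(C)C(C)(C)C
F9 | step 12 | (Z)-alkenylsilane, 18 with benzyldimethylsilyl in place of iodine | C/C(=C/[C@H](O)[C@]12O[C@H]1[C@@H]3O[Si](C(C)(C)C)(C(C)(C)C)OCC3=C[C@@H]2O[Si](C)(C)C(C)(C)C)[Si](C)(C)Cc1ccccc1
F10 | step 18 | (1R,3R,6R)-3,6-dihydroxy-2,2,6-trimethylcyclohexane-1-carbaldehyde | O=C[C@@H]1C(C)(C)[C@H](O)CC[C@@]1(C)O
F11 | step 21 | iodo tetraol, fully desilylated 18 | C/C(I)=C/[C@H](O)[C@]12O[C@H]1[C@H](O)C(CO)=C[C@@H]2O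
F12 | step 21 | diol boronate, desilylated 26 | CC1(C)OB(/C=C/[C@@H]2C(C)(C)[C@H](O)CC[C@@]2(C)O)OC1(C)C
A1 | alternative 1 | convex-face epoxide of the endo adduct | COC(=O)[C@]12O[C@H]1C(=O)[C@]3(C(=O)OC)[C@@H]4C=C[C@@H](C4)[C@@H]3C2=O
A2 | alternative 1 | endo norbornene adduct of the quinone diester | COC(=O)C1=CC(=O)[C@]2(C(=O)OC)[C@@H]3C=C[C@@H](C3)[C@@H]2C1=O
A3 | alternative 2 | trans-fused ring B cyclic carbonate with free C3″ hydroxyl | O=C1OC[C@@H]2C(C)(C)[C@H](O)CC[C@@]2(C)O1
A4 | alternative 2 | (6R)-6,7-epoxygeranyl tert-butyl carbonate | CC(C)(C)OC(=O)OC/C=C(\C)CC[C@H]1OC1(C)C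
A5 | alternative 3 | target with five hydroxyls silylated and the C1′ hydroxyl free | CC(=C/[C@H](O)[C@]12O[C@H]1[C@H](O[Si](C)(C)C(C)(C)C)C(CO[Si](C)(C)C(C)(C)C)=C[C@@H]2O[Si](C)(C)C(C)(C)C)/C=C/[C@@H]1C(C)(C)[C@H](O[Si](C)(C)C(C)(C)C)CC[C@@]1(C)O[Si](CC)(CC)CC
A6 | alternative 3 | ring A epoxy aldehyde, tris(tert-butyldimethylsilyl) ether | O=C[C@]12O[C@H]1[C@H](O[Si](C)(C)C(C)(C)C)C(CO[Si](C)(C)C(C)(C)C)=C[C@@H]2O[Si](C)(C)C(C)(C)C
A7 | alternative 3 | (E)-alkenylzinc chloride of ring B | Cl[Zn]/C=C/[C@@H]1C(C)(C)[C@H](O[Si](C)(C)C(C)(C)C)CC[C@@]1(C)O[Si](CC)(CC)CC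
A8 | alternative 3 | propyne | CC#C
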